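**Plan**

- Atom numbers (daucane skeleton): C1 quaternary methyl-bearing ring-fusion carbon, C4 carbinol carbon carrying isopropyl, C5 ring-fusion CH, C6 ester-bearing CH, C7 CH2, C8 methyl-bearing alkene carbon, C9 alkene CH, C10 ketone carbon.
- Cuts: the ester C–O bond at C6; the C8=C9 bond of the seven-membered enone; the C4–isopropyl bond; the C5–C6 and C1–C10 bonds, both leading back to 3-methylcyclopent-2-en-1-one.
- Forward order: the cyclopentane is bought; one conjugate addition/aldol flask puts an isopropenyl group (latent acetyl, C10 and C9) on C1 and the ketal-masked C6–C7–C8 arm on C5; isopropyl addition at C4 and ozonolysis follow; the seven-membered ring is closed last across C8–C9, then the C6 hydroxyl is esterified.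
- Enabling feature: the C10 ketone is flanked by quaternary C1, so it can enolise only toward the methyl carbon that becomes C9. C8 is held at the ketal level as the only electrophile, and the trans placement of the C1 and C5 arms on the five-membered ring allows only the seven-membered closure, so one TMSOTf event gives ring, C8=C9 bond and enone.
- Stereochemistry: C1 by copper-catalysed enantioselective conjugate addition; C5 and C6 relayed from it in the same flask (enolate trapped anti to the isopropenyl group, anti aldol through a closed transition state); C4 by Grignard addition anti to the C5 side chain.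

Key step: step 5

Remark: the facial sense of the copper/NHC catalyst is treated as selectable, so the ligand antipode is specified by outcome (the (S)-configured quaternary carbon of 4) and not by name.

**Step 1**
Reactants: 1 ethyl 2-(2-methyl-1,3-dioxolan-2-yl)acetate
Product: 2 2-(2-methyl-1,3-dioxolan-2-yl)acetaldehyde
Conditions: iBu2AlH (1.05 equiv), CH2Cl2, −78 °C; aq. work-up
Reagents that add atoms: none
Why: Partial reduction of an ester with iBu2AlH at −78 °C should stop at the tetrahedral aluminum hemiacetal, which releases the aldehyde only on work-up, and no stereocenter is formed.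

**Step 2**
Reactants: 3 3-methylcyclopent-2-en-1-one; 2 2-(2-methyl-1,3-dioxolan-2-yl)acetaldehyde
Product: 5 (2S,3S)-2-[(1S)-1-hydroxy-2-(2-methyl-1,3-dioxolan-2-yl)ethyl]-3-methyl-3-(prop-1-en-2-yl)cyclopentan-1-one, via aluminum enolate 4 (not isolated)
Conditions: isopropenylmagnesium bromide + Me2AlCl, Et2O, 0 °C (gives isopropenylAlMe2); Cu(OTf)2 (5 mol %), chiral sulfonate-bearing imidazolinium salt (NHC precursor, 6 mol %), 3, −30 °C; then 2, −78 → −40 °C; aq. work-up
Reagents that add atoms: isopropenylmagnesium bromide, C=C(C)[Mg]Br
Why: Copper-catalysed enantioselective conjugate addition of an alkenylaluminum to a β-substituted cyclic enone is a known route to alkenyl-bearing quaternary carbons and sets C1 under catalyst control, and the regiodefined aluminum enolate is then trapped in an aldol addition in which the aldehyde should approach the face anti to the larger isopropenyl group (C5, new bond cis to the methyl group) through a closed Zimmerman–Traxler transition state of the ring-locked (E)-enolate (C6, anti aldol).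

**Step 3**
Reactants: 5 (2S,3S)-2-[(1S)-1-hydroxy-2-(2-methyl-1,3-dioxolan-2-yl)ethyl]-3-methyl-3-(prop-1-en-2-yl)cyclopentan-1-one
Product: 6 (1R,2S,3S)-2-[(1S)-1-hydroxy-2-(2-methyl-1,3-dioxolan-2-yl)ethyl]-3-methyl-1-(propan-2-yl)-3-(prop-1-en-2-yl)cyclopentan-1-ol
Conditions: iPrMgCl (3 equiv), LaCl3·2LiCl (1 equiv), THF, 0 °C; aq. work-up
Reagents that add atoms: isopropylmagnesium chloride, CC(C)[Mg]Cl
Why: LaCl3·2LiCl-promoted Grignard 1,2-addition suppresses enolisation and β-hydride reduction of the hindered ketone, and the isopropyl group should enter the cyclopentanone face opposite to the adjacent C5 side chain (held on the other face in the magnesium chelate of the aldolate), which puts the new C4 hydroxyl cis to that side chain.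

**Step 4**
Reactants: 6 (1R,2S,3S)-2-[(1S)-1-hydroxy-2-(2-methyl-1,3-dioxolan-2-yl)ethyl]-3-methyl-1-(propan-2-yl)-3-(prop-1-en-2-yl)cyclopentan-1-ol
Product: 8 1-[(1S,2S,3R)-3-hydroxy-2-[(1S)-1-hydroxy-2-(2-methyl-1,3-dioxolan-2-yl)ethyl]-1-methyl-3-(propan-2-yl)cyclopentyl]ethan-1-one, via ozonide 7 (not isolated)
Conditions: O3, CH2Cl2, −78 °C; then PPh3, −78 °C → rt
Reagents that add atoms: ozone, [O-][O+]=O
Why: Ozonolysis with reductive work-up should cleave the only C=C bond, the 1,1-disubstituted isopropenyl group, to the methyl ketone while hydroxyls and the ketal (no acetal C–H) are inert at −78 °C, and no stereocenter is affected.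

**Step 5**
Reactants: 8 1-[(1S,2S,3R)-3-hydroxy-2-[(1S)-1-hydroxy-2-(2-methyl-1,3-dioxolan-2-yl)ethyl]-1-methyl-3-(propan-2-yl)cyclopentyl]ethan-1-one
Product: 12 (3R,3aS,4S,8aS)-3,4-dihydroxy-6,8a-dimethyl-3-(propan-2-yl)-2,3,3a,4,5,8a-hexahydroazulen-8(1H)-one, via tris-silyl enol silane 9 (not isolated), via cyclised alkoxy ketone 10 (not isolated), via bis-silyl enone 11 (not isolated)
Conditions: TMSOTf (5 equiv), iPr2NEt (5.5 equiv), CH2Cl2, −78 → 0 °C; then 1 M HCl, THF, 0 °C
Reagents that add atoms: none
Why: TMSOTf/iPr2NEt should first silylate both hydroxyls and turn the acetyl group into its enol silane (9), then open the dioxolane to an oxocarbenium ion at the ketal carbon, which the enol silane carbon attacks to give the β-(2-silyloxyethoxy) ketone 10; further TMSOTf/amine converts 10 into its enol silane, the now allylic tertiary C–O bond ionises, the alkoxy group leaves to give the conjugated enone 11, and aqueous acid removes the two silyl ethers. The closest known reaction types are the one-pot amine/TMSOTf enol silane formation–Mukaiyama aldol addition to acetals and the intramolecular silyl enol ether–acetal cyclisation to six- to eight-membered rings. The seven-membered ring closes in the 7-(enolexo)-exo-trig mode. No stereocenter is created in the product, since the ketal carbon is only transiently stereogenic in 10 and becomes sp2 on elimination, while C1, C4, C5 and C6 are neither enolisable nor ionised. The step needs a single nucleophile and a single electrophile: the ketone sits next to the quaternary C1 and can form only the methyl-side enol silane, the second carbonyl stays at the ketal level so its α-carbons cannot act as nucleophiles, and the trans arms on the cyclopentane rule out any smaller ring. Because the second carbonyl is unmasked only as the C–C bond forms, no free ketone with the C6 oxygen in its β-position is exposed to base, which avoids β-elimination.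

**Step 6**
Reactants: 12 (3R,3aS,4S,8aS)-3,4-dihydroxy-6,8a-dimethyl-3-(propan-2-yl)-2,3,3a,4,5,8a-hexahydroazulen-8(1H)-one; 13 3,4,5-trimethoxybenzoyl chloride
Product: 14 (3R,3aS,4S,8aS)-3-hydroxy-6,8a-dimethyl-8-oxo-3-(propan-2-yl)-1,2,3,3a,4,5,8,8a-octahydroazulen-4-yl 3,4,5-trimethoxybenzoate
Conditions: Et3N, DMAP (cat.), CH2Cl2, 0 °C → rt
Reagents that add atoms: none
Why: DMAP-catalysed acylation with an acid chloride should esterify the secondary C6 hydroxyl while the hindered tertiary C4 hydroxyl stays free, and no stereocenter is touched.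

**Compound list**

1 | ethyl 2-(2-methyl-1,3-dioxolan-2-yl)acetate | CCOC(=O)CC1(C)OCCO1 | starting material
2 | 2-(2-methyl-1,3-dioxolan-2-yl)acetaldehyde | O=CCC1(C)OCCO1 | intermediate
3 | 3-methylcyclopent-2-en-1-one | CC1=CC(=O)CC1 | starting material
4 | dimethylaluminum (S)-3-methyl-3-(prop-1-en-2-yl)cyclopent-1-en-1-olate (formed in the flask) | C=C(C)[C@@]1(C)CCC(O[Al](C)C)=C1 | intermediate
5 | (2S,3S)-2-[(1S)-1-hydroxy-2-(2-methyl-1,3-dioxolan-2-yl)ethyl]-3-methyl-3-(prop-1-en-2-yl)cyclopentan-1-one (anti aldol, side chain cis to the ring methyl) | C=C(C)[C@@]1(C)CCC(=O)[C@@H]1[C@@H](O)CC2(C)OCCO2 | intermediate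
6 | (1R,2S,3S)-2-[(1S)-1-hydroxy-2-(2-methyl-1,3-dioxolan-2-yl)ethyl]-3-methyl-1-(propan-2-yl)-3-(prop-1-en-2-yl)cyclopentan-1-ol | C=C(C)[C@@]1(C)CC[C@@](O)(C(C)C)[C@@H]1[C@@H](O)CC2(C)OCCO2 | intermediate
7 | secondary ozonide of 6 (3-methyl-1,2,4-trioxolan-3-yl group in place of the isopropenyl group; formed in the flask) | CC1(OCOO1)[C@@]2(C)CC[C@@](O)(C(C)C)[C@@H]2[C@@H](O)CC3(C)OCCO3 | intermediate
8 | 1-[(1S,2S,3R)-3-hydroxy-2-[(1S)-1-hydroxy-2-(2-methyl-1,3-dioxolan-2-yl)ethyl]-1-methyl-3-(propan-2-yl)cyclopentyl]ethan-1-one | CC(=O)[C@@]1(C)CC[C@@](O)(C(C)C)[C@@H]1[C@@H](O)CC2(C)OCCO2 | intermediate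
9 | tris(trimethylsilyl) derivative of 8: trimethylsilyl enol ether of the acetyl group, both hydroxyls as trimethylsilyl ethers (formed in the flask) | C=C(O[Si](C)(C)C)[C@@]1(C)CC[C@@](O[Si](C)(C)C)(C(C)C)[C@@H]1[C@@H](O[Si](C)(C)C)CC2(C)OCCO2 | intermediate
10 | cyclised β-[2-(trimethylsilyloxy)ethoxy] ketone, bis(trimethylsilyl) ether, mixture at the alkoxy-bearing carbon (formed in the flask) | C[Si](C)(C)O[C@H]1CC(C)(OCCO[Si](C)(C)C)CC(=O)[C@@]2(C)CC[C@@](O[Si](C)(C)C)(C(C)C)[C@H]12 | intermediate
11 | bis(trimethylsilyl) ether of 12 (formed in the flask) | C[Si](C)(C)O[C@H]1CC(C)=CC(=O)[C@@]2(C)CC[C@@](O[Si](C)(C)C)(C(C)C)[C@H]12 | intermediate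
12 | (3R,3aS,4S,8aS)-3,4-dihydroxy-6,8a-dimethyl-3-(propan-2-yl)-2,3,3a,4,5,8a-hexahydroazulen-8(1H)-one | O[C@H]1CC(C)=CC(=O)[C@@]2(C)CC[C@@](O)(C(C)C)[C@H]12 | intermediate
13 | 3,4,5-trimethoxybenzoyl chloride | COc1cc(C(=O)Cl)cc(OC)c1OC | starting material
14 | (3R,3aS,4S,8aS)-3-hydroxy-6,8a-dimethyl-8-oxo-3-(propan-2-yl)-1,2,3,3a,4,5,8,8a-octahydroazulen-4-yl 3,4,5-trimethoxybenzoate | COc1cc(C(=O)O[C@H]2CC(C)=CC(=O)[C@@]3(C)CC[C@@](O)(C(C)C)[C@H]23)cc(OC)c1OC | target

**Step count and risks**

Total step count: 6. Longest linear sequence: 6 steps (1 → 2 → 5 → 6 → 8 → 12 → 14).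

Steps most likely to fail:

1. Step 5. Proton loss from the ketal-derived oxocarbenium ion (enol ether formation) may outrun the seven-membered ring closure, and over-silylation of the new enone may lead to ionisation of the C6 oxygen. The fallback sets out from 8 and comes back at 12, and replaces the Lewis-acid closure by a reductive, base-free enolate generation. Ketone 8 would be converted with LiN(SiMe3)2/TMSCl into the tris-silyl enol silane 9, here used as a discrete crude material, and brominated with NBS at the only α-carbon to give the α-bromo ketone bis(trimethylsilyl) ether F1. Aqueous acid (1 M HCl, THF) would remove the silyl ethers and the dioxolane to give the bromo diketone diol F2. SmI2 (THF, −78 °C) would then reduce the C–Br bond to a samarium enolate under neutral conditions and close the ring in an intramolecular Reformatsky reaction, giving the cyclic β-hydroxy ketone F3. A catalytic amount of TsOH would dehydrate F3 to 12.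

2. Step 2. Enantiocontrol may be incomplete in the transfer of a non-silylated alkenyl group to a five-membered enone, aldol trapping of the hindered aluminum enolate may be slow, and facial discrimination between methyl and isopropenyl at C1 during trapping may be poor. The fallback sets out from 3 (with 2) and comes back at 8, and changes the alkenyl donor and the way the acetyl group is unmasked. The much bulkier 1-(trimethylsilyl)vinyl group would be delivered from the alane made by hydroalumination of ethynyltrimethylsilane with iBu2AlH, a reagent class with precedent on five-membered β-substituted enones. Copper/NHC-catalysed addition and trapping with 2 would give the silylvinyl aldol F4, and isopropyl addition as in step 3 the silylvinyl diol F5. Epoxidation with mCPBA would give the epoxysilane F6. Aqueous acid, which hydrolyses the epoxysilane to the methyl ketone and also cleaves the ketal, would give the diketone diol F7. Selective dioxolane formation at the unhindered side-chain ketone (ethylene glycol, PPTS), the acetyl group on the quaternary carbon being too hindered to ketalise, would return 8.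

3. Step 3. Enolisation or β-hydride reduction may compete with addition, the aldolate may undergo retro-aldol cleavage, or attack may occur on the wrong carbonyl face. The fallback sets out from 5 and comes back at 6, and changes both substrate and reagent class. The hydroxyl of 5 would be capped as the triethylsilyl ether F8 (TESCl, imidazole), which removes the aldolate and adds bulk on the face that must stay closed. The isopropyl group would then be added as the non-basic organocerium reagent (iPrLi, CeCl3, THF, −78 °C) to give the tertiary alcohol triethylsilyl ether F9, and TBAF would free the secondary hydroxyl to give 6.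

**Further compounds**

F1 | step 5 | α-bromo ketone bis(trimethylsilyl) ether with intact dioxolane | BrCC(=O)[C@@]1(C)CC[C@@](O[Si](C)(C)C)(C(C)C)[C@@H]1[C@@H](O[Si](C)(C)C)CC2(C)OCCO2
F2 | step 5 | bromo diketone diol | BrCC(=O)[C@@]1(C)CC[C@@](O)(C(C)C)[C@@H]1[C@@H](O)CC(C)=O
F3 | step 5 | cyclic β-hydroxy ketone (mixture at the new carbinol carbon) | O[C@H]1CC(C)(O)CC(=O)[C@@]2(C)CC[C@@](O)(C(C)C)[C@H]12
F4 | step 2 | silylvinyl aldol (1-(trimethylsilyl)vinyl analogue of 5) | C=C([Si](C)(C)C)[C@@]1(C)CCC(=O)[C@@H]1[C@@H](O)CC2(C)OCCO2
F5 | step 2 | silylvinyl diol (1-(trimethylsilyl)vinyl analogue of 6) | C=C([Si](C)(C)C)[C@@]1(C)CC[C@@](O)(C(C)C)[C@@H]1[C@@H](O)CC2(C)OCCO2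
F6 | step 2 | epoxysilane (2-(trimethylsilyl)oxiran-2-yl group on C1, mixture at the oxirane carbon) | C[Si](C)(C)C1(CO1)[C@@]2(C)CC[C@@](O)(C(C)C)[C@@H]2[C@@H](O)CC3(C)OCCO3
F7 | step 2 | diketone diol (8 without the dioxolane) | CC(=O)[C@@]1(C)CC[C@@](O)(C(C)C)[C@@H]1[C@@H](O)CC(C)=O
F8 | step 3 | triethylsilyl ether of 5 | C=C(C)[C@@]1(C)CCC(=O)[C@@H]1[C@@H](O[Si](CC)(CC)CC)CC2(C)OCCO2
F9 | step 3 | triethylsilyl ether of 6 (secondary oxygen silylated) | C=C(C)[C@@]1(C)CC[C@@](O)(C(C)C)[C@@H]1[C@@H](O[Si](CC)(CC)CC)CC2(C)OCCO2
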